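**Plan**
- Retrosynthesis, in order: (1) the nineteen O-benzyl groups and the two galloyl C(=O)–O3 bonds of the middle and bottom units; (2) the C4–C4a bond of the top flavan unit together with its C4–H, which opens top ring C to an aryl ketone; (3) the ketone C4–C8 bond to ring A of the middle unit; (4) the C2–O1 aryl ether and the C2–C3 aldol bond of the three-carbon top chain; (5) the 4β→8 bond of the lower dimer.
- Forward: (−)-epicatechin gives the benzylated, C8-brominated, bis-silylated 4β→8 dimer 6. A syn glycolate aldol, amide exchange and O-arylation give the open-chain top unit 13. Aryllithium acylation gives ketone 15. Reductive Friedel–Crafts cyclisation closes top ring C (18). TBS-to-galloyl exchange and hydrogenolysis finish.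
- Enabling feature: top C4 is a diarylmethine carbon between two phloroglucinol-type rings (C4a of top ring A, C8 of middle ring A). As a ketone it is attacked by either of the two equivalent ortho carbons of the symmetrical 3,5-dioxygenated aryl ether, and the doubly benzylic cation that follows accepts hydride.
- Stereochemistry: lower-unit C2/C3 come from (−)-epicatechin; middle C4 (4β) from anti attack on its C4 cation; top C2/C3 from the Evans syn-aldol, kept through O-arylation with retention; top C4 (4α, all-cis) from hydride delivery anti to the C3 oxygen in the key step.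
- Protecting groups: top O3 is a benzyl ether from the glycolate; middle and bottom O3 are TBS ethers through the organolithium and acid steps, then exchanged for tri-O-benzylgalloyl esters.

Key step: step 10

Assumption: the SMILES is read as drawn, with a 2,3-cis-3,4-cis top unit (2R,3R,4S) and a 2,3-cis-3,4-trans middle unit (2R,3R,4S).

**Route**

Step 1
Reactants: 1 (−)-epicatechin
Product: 2 5,7,3',4'-tetra-O-benzyl-(−)-epicatechin
Conditions: BnBr, K2CO3, DMF, 0 °C → rt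
Reagents that add atoms: benzyl bromide, BrCc1ccccc1
Why: Williamson etherification in which carbonate deprotonates only the four phenols, so the C3 alcohol stays free and no stereocentre is touched.

Step 2
Reactants: 2 5,7,3',4'-tetra-O-benzyl-(−)-epicatechin
Product: 3 5,7,3',4'-tetra-O-benzyl-4β-(2-ethoxyethoxy)epicatechin
Conditions: DDQ, EtOCH2CH2OH, CH2Cl2, rt
Reagents that add atoms: 2-ethoxyethanol, CCOCCO
Why: DDQ-mediated benzylic C–H oxidation at C4 (hydride abstraction activated by ring A), with the alcohol adding anti to the axial C3–OH to give the 4β ether.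

Step 3
Reactants: 3 5,7,3',4'-tetra-O-benzyl-4β-(2-ethoxyethoxy)epicatechin
Product: 4 8-bromo-5,7,3',4'-tetra-O-benzyl-4β-(2-ethoxyethoxy)epicatechin
Conditions: NBS, CH2Cl2, −78 °C → rt
Reagents that add atoms: N-bromosuccinimide, O=C1CCC(=O)N1Br
Why: Electrophilic aromatic bromination at C8, the most nucleophilic position of benzylated ring A, where the bromine later blocks self-condensation and serves as the lithiation handle.

Step 4
Reactants: 4 8-bromo-5,7,3',4'-tetra-O-benzyl-4β-(2-ethoxyethoxy)epicatechin and 2 5,7,3',4'-tetra-O-benzyl-(−)-epicatechin (3 equiv)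
Product: 5 8-bromo-[5,7,3',4'-tetra-O-benzylepicatechin]-(4β→8)-[5,7,3',4'-tetra-O-benzylepicatechin], both C3 hydroxyls free
Conditions: TMSOTf (cat.), CH2Cl2, −78 °C; Et3N quench
Reagents that add atoms: none
Why: Lewis-acid-mediated Friedel–Crafts-type interflavan coupling in which ionisation of the 4-alkoxy group is followed by attack of C8 of 2 anti to the C3 oxygen, setting the 4β (3,4-trans) centre while the C8 bromine of 4 prevents self-condensation.

Step 5
Reactants: 5 bromo dimer diol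
Product: 6 bis-TBS ether of 5 (both C3 oxygens silylated)
Conditions: TBSOTf, 2,6-lutidine, CH2Cl2, 0 °C → rt
Reagents that add atoms: tert-butyldimethylsilyl triflate, CC(C)(C)[Si](C)(C)OS(=O)(=O)C(F)(F)F
Why: Silyl triflate silylation is strong enough for the two hindered secondary alcohols and gives ethers that tolerate aryllithium and brief exposure to CF3CO2H.

Step 6
Reactants: 7 3,4-bis(benzyloxy)benzaldehyde and 8 (S)-4-benzyl-3-[(benzyloxy)acetyl]oxazolidin-2-one
Product: 10 (S)-4-benzyl-3-[(2S,3R)-2-(benzyloxy)-3-[3,4-bis(benzyloxy)phenyl]-3-hydroxypropanoyl]oxazolidin-2-one, via dibutylboron Z-enolate 9 (not isolated)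
Conditions: Bu2BOTf, Et3N, CH2Cl2, −78 → 0 °C; then 7, −78 → 0 °C; H2O2, pH 7 buffer, MeOH
Reagents that add atoms: none
Why: Evans syn-aldol in which the Z boron enolate reacts through a Zimmerman–Traxler chair on the face opposite the auxiliary benzyl group, setting the (2S,3R) syn pair that becomes C3 and C2 of the top flavan unit.

Step 7
Reactants: 10 aldol adduct
Product: 11 (2S,3R)-2-(benzyloxy)-3-[3,4-bis(benzyloxy)phenyl]-3-hydroxy-N-methoxy-N-methylpropanamide
Conditions: Me(MeO)NH·HCl, AlMe3, CH2Cl2, −20 → 0 °C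
Reagents that add atoms: N,O-dimethylhydroxylamine hydrochloride, CNOC.Cl
Why: Aluminium amide aminolysis of the N-acyl oxazolidinone (Weinreb amide formation), assisted by the free β-hydroxyl and leaving both stereocentres untouched.

Step 8
Reactants: 11 β-hydroxy Weinreb amide and 12 1-bromo-3,5-bis(benzyloxy)benzene
Product: 13 (2S,3R)-2-(benzyloxy)-3-[3,4-bis(benzyloxy)phenyl]-3-[3,5-bis(benzyloxy)phenoxy]-N-methoxy-N-methylpropanamide
Conditions: [Pd(C3H5)Cl]2 (cat.), RockPhos, Cs2CO3, toluene, 90 °C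
Reagents that add atoms: none
Why: Palladium-catalysed C–O cross-coupling (Buchwald–Hartwig etherification) of a secondary alcohol with an aryl bromide, which forms the aryl–O bond without breaking the carbinol C–O bond, so the benzylic centre is retained, and which uses only a weak carbonate base.

Step 9
Reactants: 6 bromo dimer bis-TBS ether and 13 aryl ether Weinreb amide
Product: 15 C8 aryl ketone (dimer of 6 in which the bromine at C8 of the upper unit is replaced by the (2S,3R)-2-(benzyloxy)-3-[3,4-bis(benzyloxy)phenyl]-3-[3,5-bis(benzyloxy)phenoxy]propanoyl group), via aryllithium 14 (not isolated)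
Conditions: t-BuLi (2 equiv), THF, −78 °C; then 13, −78 → −40 °C; aq. NH4Cl
Reagents that add atoms: none
Why: Bromine–lithium exchange followed by acylation of the aryllithium with a Weinreb amide, whose chelated tetrahedral adduct stops over-addition and leaves the α- and β-stereocentres intact at low temperature.

Step 10
Reactants: 15 ketone
Product: 18 protected trimer, via tertiary carbinol 16 (not isolated), via benzylic cation 17 (not isolated)
Conditions: Et3SiH (excess), CF3CO2H, CH2Cl2, −20 → 0 °C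
Reagents that add atoms: none
Why: Proposed new method: CF3CO2H activates the twisted, α-alkoxy aryl ketone of 15, one of the two equivalent carbons ortho to the ether oxygen of the 3,5-bis(benzyloxy)phenoxy group adds to the carbonyl carbon (intramolecular Friedel–Crafts hydroxyalkylation) to give carbinol 16, which ionises to the doubly benzylic cation 17 and is reduced by Et3SiH (ionic hydrogenation). The closest known reaction types are the acid-mediated cyclodehydration of 3-aryloxypropyl aryl ketones to 4-aryl-2H-chromenes and the hydride reduction of 4-aryl-4-hydroxyflavans under CF3CO2H, the new element being their union with interception of the cation before loss of H3. Ring C of the top unit is closed in the 6-exo-trig mode (arene carbon onto C=O), and no other ring forms. The one new stereocentre, top C4, is controlled by the adjacent C3: in the half-chair cation the C2 aryl is equatorial and the C3 benzyloxy axial, and hydride enters axially on the face anti to that C–O bond, so the C8-linked middle unit ends cis to O3 and to the C2 aryl (4α, all-cis). The step needs chemoselectivity (cyclisation before direct reduction of the ketone, reduction before loss of H3 or ionisation of the benzylic C2–O bond), which the intramolecular trioxygenated nucleophile, the weak hydride donor used in excess and the low temperature are meant to secure. Regioselectivity is built in, since the aryl ether is symmetrical and its para carbon cannot reach C4.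

Step 11
Reactants: 18 protected trimer
Product: 19 trimer diol (middle and bottom C3 hydroxyls free, top O3 benzylated)
Conditions: Bu4NF, THF, 0 °C → rt
Reagents that add atoms: none
Why: Fluoride-mediated desilylation removes only the two TBS ethers, since benzyl ethers and the interflavan bonds are inert to fluoride.

Step 12
Reactants: 19 trimer diol and 20 3,4,5-tris(benzyloxy)benzoic acid (3 equiv used, two equivalents incorporated)
Product: 21 bis(tri-O-benzylgallate) of 19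
Conditions: DCC (3 equiv), DMAP, CH2Cl2, rt
Reagents that add atoms: 3,4,5-tris(benzyloxy)benzoic acid (the second equivalent of 20), OC(=O)c1cc(OCc2ccccc2)c(OCc2ccccc2)c(OCc2ccccc2)c1
Why: Steglich esterification with two equivalents of the acid acylates the two free secondary C3 hydroxyls, one galloyl unit on each, the top C3 oxygen being masked as its benzyl ether.

Step 13
Reactants: 21 perbenzylated trimer digallate
Product: 22 CNP0279403.2
Conditions: H2 (1 atm), Pd(OH)2/C, THF/MeOH/H2O, rt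
Reagents that add atoms: none
Why: Hydrogenolysis of all nineteen O-benzyl groups under neutral conditions should leave the gallate esters, the acid-labile interflavan bonds and every stereocentre intact.

**Compound list**

1 | (−)-epicatechin | O[C@@H]1Cc2c(O)cc(O)cc2O[C@@H]1c1ccc(O)c(O)c1 | starting material
2 | 5,7,3',4'-tetra-O-benzyl-(−)-epicatechin | O[C@@H]1Cc2c(OCc3ccccc3)cc(OCc3ccccc3)cc2O[C@@H]1c1ccc(OCc2ccccc2)c(OCc2ccccc2)c1 | intermediate
3 | 5,7,3',4'-tetra-O-benzyl-4β-(2-ethoxyethoxy)epicatechin (4-alkoxy trans to 3-OH) | O[C@@H]1[C@@H](OCCOCC)c2c(OCc3ccccc3)cc(OCc3ccccc3)cc2O[C@@H]1c1ccc(OCc2ccccc2)c(OCc2ccccc2)c1 | intermediate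
4 | 8-bromo-5,7,3',4'-tetra-O-benzyl-4β-(2-ethoxyethoxy)epicatechin | O[C@@H]1[C@@H](OCCOCC)c2c(OCc3ccccc3)cc(OCc3ccccc3)c(Br)c2O[C@@H]1c1ccc(OCc2ccccc2)c(OCc2ccccc2)c1 | intermediate
5 | 8-bromo-[5,7,3',4'-tetra-O-benzylepicatechin]-(4β→8)-[5,7,3',4'-tetra-O-benzylepicatechin] | O[C@@H]1[C@@H](c2c(OCc3ccccc3)cc(OCc3ccccc3)c3c2O[C@H](c2ccc(OCc4ccccc4)c(OCc4ccccc4)c2)[C@H](O)C3)c2c(OCc3ccccc3)cc(OCc3ccccc3)c(Br)c2O[C@@H]1c1ccc(OCc2ccccc2)c(OCc2ccccc2)c1 | intermediate
6 | bis(3-O-TBS) ether of 5 | CC(C)(C)[Si](C)(C)O[C@@H]1[C@@H](c2c(OCc3ccccc3)cc(OCc3ccccc3)c3c2O[C@H](c2ccc(OCc4ccccc4)c(OCc4ccccc4)c2)[C@H](O[Si](C)(C)C(C)(C)C)C3)c2c(OCc3ccccc3)cc(OCc3ccccc3)c(Br)c2O[C@@H]1c1ccc(OCc2ccccc2)c(OCc2ccccc2)c1 | intermediate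
7 | 3,4-bis(benzyloxy)benzaldehyde | O=Cc1ccc(OCc2ccccc2)c(OCc2ccccc2)c1 | starting material
8 | (S)-4-benzyl-3-[(benzyloxy)acetyl]oxazolidin-2-one | O=C(COCc1ccccc1)N1[C@@H](Cc2ccccc2)COC1=O | starting material
9 | dibutylboron (Z)-enolate of 8 | CCCCB(CCCC)O/C(=C\OCc1ccccc1)N1[C@@H](Cc2ccccc2)COC1=O | intermediate
10 | (S)-4-benzyl-3-[(2S,3R)-2-(benzyloxy)-3-[3,4-bis(benzyloxy)phenyl]-3-hydroxypropanoyl]oxazolidin-2-one | O[C@H](c1ccc(OCc2ccccc2)c(OCc2ccccc2)c1)[C@H](OCc1ccccc1)C(=O)N1[C@@H](Cc2ccccc2)COC1=O | intermediate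
11 | (2S,3R)-2-(benzyloxy)-3-[3,4-bis(benzyloxy)phenyl]-3-hydroxy-N-methoxy-N-methylpropanamide | O[C@H](c1ccc(OCc2ccccc2)c(OCc2ccccc2)c1)[C@H](OCc1ccccc1)C(=O)N(C)OC | intermediate
12 | 1-bromo-3,5-bis(benzyloxy)benzene | Brc1cc(OCc2ccccc2)cc(OCc2ccccc2)c1 | starting material
13 | (2S,3R)-2-(benzyloxy)-3-[3,4-bis(benzyloxy)phenyl]-3-[3,5-bis(benzyloxy)phenoxy]-N-methoxy-N-methylpropanamide | O(c1cc(OCc2ccccc2)cc(OCc2ccccc2)c1)[C@H](c1ccc(OCc2ccccc2)c(OCc2ccccc2)c1)[C@H](OCc1ccccc1)C(=O)N(C)OC | intermediate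
14 | C8-lithio dimer (aryllithium from 6) | CC(C)(C)[Si](C)(C)O[C@@H]1[C@@H](c2c(OCc3ccccc3)cc(OCc3ccccc3)c3c2O[C@H](c2ccc(OCc4ccccc4)c(OCc4ccccc4)c2)[C@H](O[Si](C)(C)C(C)(C)C)C3)c2c(OCc3ccccc3)cc(OCc3ccccc3)c([Li])c2O[C@@H]1c1ccc(OCc2ccccc2)c(OCc2ccccc2)c1 | intermediate
15 | C8 aryl ketone: dimer bis-TBS ether bearing the (2S,3R)-2-(benzyloxy)-3-aryl-3-aryloxypropanoyl chain at C8 of the upper unit | CC(C)(C)[Si](C)(C)O[C@@H]1[C@@H](c2c(OCc3ccccc3)cc(OCc3ccccc3)c3c2O[C@H](c2ccc(OCc4ccccc4)c(OCc4ccccc4)c2)[C@H](O[Si](C)(C)C(C)(C)C)C3)c2c(OCc3ccccc3)cc(OCc3ccccc3)c(C(=O)[C@@H](OCc3ccccc3)[C@@H](c3ccc(OCc4ccccc4)c(OCc4ccccc4)c3)Oc3cc(OCc4ccccc4)cc(OCc4ccccc4)c3)c2O[C@@H]1c1ccc(OCc2ccccc2)c(OCc2ccccc2)c1 | intermediate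
16 | cyclised tertiary carbinol, [3,5,7,3',4'-penta-O-benzyl-4-hydroxyepicatechin]-(4→8)-dimer bis-TBS ether, C4 configuration open | CC(C)(C)[Si](C)(C)O[C@@H]1[C@@H](c2c(OCc3ccccc3)cc(OCc3ccccc3)c3c2O[C@H](c2ccc(OCc4ccccc4)c(OCc4ccccc4)c2)[C@H](O[Si](C)(C)C(C)(C)C)C3)c2c(OCc3ccccc3)cc(OCc3ccccc3)c(C3(O)c4c(OCc5ccccc5)cc(OCc5ccccc5)cc4O[C@H](c4ccc(OCc5ccccc5)c(OCc5ccccc5)c4)[C@@H]3OCc3ccccc3)c2O[C@@H]1c1ccc(OCc2ccccc2)c(OCc2ccccc2)c1 | intermediate
17 | doubly benzylic top C4 cation (trifluoroacetate ion pair) | CC(C)(C)[Si](C)(C)O[C@@H]1[C@@H](c2c(OCc3ccccc3)cc(OCc3ccccc3)c3c2O[C@H](c2ccc(OCc4ccccc4)c(OCc4ccccc4)c2)[C@H](O[Si](C)(C)C(C)(C)C)C3)c2c(OCc3ccccc3)cc(OCc3ccccc3)c([C+]3c4c(OCc5ccccc5)cc(OCc5ccccc5)cc4O[C@H](c4ccc(OCc5ccccc5)c(OCc5ccccc5)c4)[C@@H]3OCc3ccccc3)c2O[C@@H]1c1ccc(OCc2ccccc2)c(OCc2ccccc2)c1.[O-]C(=O)C(F)(F)F | intermediate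
18 | protected trimer | CC(C)(C)[Si](C)(C)O[C@@H]1[C@@H](c2c(OCc3ccccc3)cc(OCc3ccccc3)c3c2O[C@H](c2ccc(OCc4ccccc4)c(OCc4ccccc4)c2)[C@H](O[Si](C)(C)C(C)(C)C)C3)c2c(OCc3ccccc3)cc(OCc3ccccc3)c([C@@H]3c4c(OCc5ccccc5)cc(OCc5ccccc5)cc4O[C@H](c4ccc(OCc5ccccc5)c(OCc5ccccc5)c4)[C@@H]3OCc3ccccc3)c2O[C@@H]1c1ccc(OCc2ccccc2)c(OCc2ccccc2)c1 | intermediate
19 | trimer diol (middle and bottom 3-OH free, top 3-O-benzyl) | O[C@@H]1[C@@H](c2c(OCc3ccccc3)cc(OCc3ccccc3)c3c2O[C@H](c2ccc(OCc4ccccc4)c(OCc4ccccc4)c2)[C@H](O)C3)c2c(OCc3ccccc3)cc(OCc3ccccc3)c([C@@H]3c4c(OCc5ccccc5)cc(OCc5ccccc5)cc4O[C@H](c4ccc(OCc5ccccc5)c(OCc5ccccc5)c4)[C@@H]3OCc3ccccc3)c2O[C@@H]1c1ccc(OCc2ccccc2)c(OCc2ccccc2)c1 | intermediate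
20 | 3,4,5-tris(benzyloxy)benzoic acid | OC(=O)c1cc(OCc2ccccc2)c(OCc2ccccc2)c(OCc2ccccc2)c1 | starting material
21 | perbenzylated trimer bis(tri-O-benzylgallate) | O=C(O[C@@H]1[C@@H](c2c(OCc3ccccc3)cc(OCc3ccccc3)c3c2O[C@H](c2ccc(OCc4ccccc4)c(OCc4ccccc4)c2)[C@H](OC(=O)c2cc(OCc4ccccc4)c(OCc4ccccc4)c(OCc4ccccc4)c2)C3)c2c(OCc3ccccc3)cc(OCc3ccccc3)c([C@@H]3c4c(OCc5ccccc5)cc(OCc5ccccc5)cc4O[C@H](c4ccc(OCc5ccccc5)c(OCc5ccccc5)c4)[C@@H]3OCc3ccccc3)c2O[C@@H]1c1ccc(OCc2ccccc2)c(OCc2ccccc2)c1)c1cc(OCc2ccccc2)c(OCc2ccccc2)c(OCc2ccccc2)c1 | intermediate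
22 | CNP0279403.2 | O=C(O[C@@H]1[C@@H](c2c(O)cc(O)c3c2O[C@H](c2ccc(O)c(O)c2)[C@H](OC(=O)c2cc(O)c(O)c(O)c2)C3)c2c(O)cc(O)c([C@@H]3c4c(O)cc(O)cc4O[C@H](c4ccc(O)c(O)c4)[C@@H]3O)c2O[C@@H]1c1ccc(O)c(O)c1)c1cc(O)c(O)c(O)c1 | target

**Summary**

Total step count: 13. Longest linear sequence: 10 steps (steps 1–5 and 9–13).

Steps most likely to fail:

Step 10. The ketone may be reduced by the silane before it cyclises; the cation may lose H3 and scramble C3; or the open-chain benzylic C2–O aryl ether may ionise under acid before ring closure. The fallback uses known chemistry and forms the interflavan C4–C8 bond last, not C4–C4a. It sets out from 6, with its ketone partner made from 2. O-Benzylation of 2 (NaH, BnBr, DMF) should give 3,5,7,3',4'-penta-O-benzylepicatechin F1. DDQ in wet CH2Cl2 should give its 4β-hydroxy derivative F2. Dess–Martin oxidation should give (2R,3S)-3,5,7-tris(benzyloxy)-2-[3,4-bis(benzyloxy)phenyl]chroman-4-one F3. Aryllithium 14 (from 6, t-BuLi, THF, −78 °C) is added to F3 to give carbinol 16. Reduction with Bu3SnH/CF3CO2H in CH2Cl2, with hydride entering anti to O3, comes back to the route at 18.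

Step 9. The hindered, basic aryllithium may enolise the α-benzyloxy amide and expel the β-aryloxide, or add too slowly and be quenched. The fallback sets out from 13. Reduction with i-Bu2AlH (THF, −78 °C) should give (2S,3R)-2-(benzyloxy)-3-[3,4-bis(benzyloxy)phenyl]-3-[3,5-bis(benzyloxy)phenoxy]propanal F4. Addition of aryllithium 14 at −78 °C should give the secondary carbinols F5, whose new carbinol centre is of no consequence. Oxidation with Dess–Martin periodinane/NaHCO3 comes back to the route at 15.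

Step 8. β-Hydride elimination may occur from the palladium alkoxide of the benzylic alcohol, or the base may cause retro-aldol cleavage or β-elimination of the β-oxygenated amide. The fallback moves the arylation to a carbonyl-free substrate and to copper, and sets out from 10. LiBH4 (THF/MeOH) removes the auxiliary to give (1R,2R)-2-(benzyloxy)-1-[3,4-bis(benzyloxy)phenyl]propane-1,3-diol F6. TIPSCl/imidazole protects the primary alcohol as the TIPS ether F7. Ullmann-type etherification with 12 (CuI, 3,4,7,8-tetramethyl-1,10-phenanthroline, Cs2CO3, toluene, 110 °C) should give the aryl ether F8 with retention. Bu4NF frees the primary alcohol F9. Dess–Martin oxidation gives aldehyde F4, which is carried through carbinols F5 as described for step 9 and comes back to the route at 15.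

Further compounds
F1 | step 10 | 3,5,7,3',4'-penta-O-benzyl-(−)-epicatechin | O(Cc1ccccc1)[C@@H]1Cc2c(OCc3ccccc3)cc(OCc3ccccc3)cc2O[C@@H]1c1ccc(OCc2ccccc2)c(OCc2ccccc2)c1
F2 | step 10 | 3,5,7,3',4'-penta-O-benzyl-4β-hydroxyepicatechin | O(Cc1ccccc1)[C@@H]1[C@@H](O)c2c(OCc3ccccc3)cc(OCc3ccccc3)cc2O[C@@H]1c1ccc(OCc2ccccc2)c(OCc2ccccc2)c1
F3 | step 10 | (2R,3S)-3,5,7-tris(benzyloxy)-2-[3,4-bis(benzyloxy)phenyl]chroman-4-one | O(Cc1ccccc1)[C@@H]1C(=O)c2c(OCc3ccccc3)cc(OCc3ccccc3)cc2O[C@@H]1c1ccc(OCc2ccccc2)c(OCc2ccccc2)c1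
F4 | step 9 | (2S,3R)-2-(benzyloxy)-3-[3,4-bis(benzyloxy)phenyl]-3-[3,5-bis(benzyloxy)phenoxy]propanal | O=C[C@@H](OCc1ccccc1)[C@@H](c1ccc(OCc2ccccc2)c(OCc2ccccc2)c1)Oc1cc(OCc2ccccc2)cc(OCc2ccccc2)c1
F5 | step 9 | secondary carbinols from 14 and F4 (dimer bis-TBS ether bearing the 1-hydroxy-(2R,3R)-2-(benzyloxy)-3-aryl-3-aryloxypropyl chain at C8, carbinol centre open) | CC(C)(C)[Si](C)(C)O[C@@H]1[C@@H](c2c(OCc3ccccc3)cc(OCc3ccccc3)c3c2O[C@H](c2ccc(OCc4ccccc4)c(OCc4ccccc4)c2)[C@H](O[Si](C)(C)C(C)(C)C)C3)c2c(OCc3ccccc3)cc(OCc3ccccc3)c(C(O)[C@@H](OCc3ccccc3)[C@@H](c3ccc(OCc4ccccc4)c(OCc4ccccc4)c3)Oc3cc(OCc4ccccc4)cc(OCc4ccccc4)c3)c2O[C@@H]1c1ccc(OCc2ccccc2)c(OCc2ccccc2)c1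
F6 | step 8 | (1R,2R)-2-(benzyloxy)-1-[3,4-bis(benzyloxy)phenyl]propane-1,3-diol | O[C@H](c1ccc(OCc2ccccc2)c(OCc2ccccc2)c1)[C@H](OCc1ccccc1)CO
F7 | step 8 | (1R,2R)-2-(benzyloxy)-1-[3,4-bis(benzyloxy)phenyl]-3-[(triisopropylsilyl)oxy]propan-1-ol | O[C@H](c1ccc(OCc2ccccc2)c(OCc2ccccc2)c1)[C@H](OCc1ccccc1)CO[Si](C(C)C)(C(C)C)C(C)C
F8 | step 8 | [(2R,3R)-2-(benzyloxy)-3-[3,4-bis(benzyloxy)phenyl]-3-[3,5-bis(benzyloxy)phenoxy]propoxy]triisopropylsilane | O(c1cc(OCc2ccccc2)cc(OCc2ccccc2)c1)[C@H](c1ccc(OCc2ccccc2)c(OCc2ccccc2)c1)[C@H](OCc1ccccc1)CO[Si](C(C)C)(C(C)C)C(C)C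
F9 | step 8 | (2R,3R)-2-(benzyloxy)-3-[3,4-bis(benzyloxy)phenyl]-3-[3,5-bis(benzyloxy)phenoxy]propan-1-ol | O(c1cc(OCc2ccccc2)cc(OCc2ccccc2)c1)[C@H](c1ccc(OCc2ccccc2)c(OCc2ccccc2)c1)[C@H](OCc1ccccc1)CO
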